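**Retrosynthetic overview**
1. The usual Suzuki union of a 6-haloflavone with an 8-borylflavone is not used. Both pyranone rings are cut at once: target ⇒ protected biflavone ⇒ one biaryl bis-salicylaldehyde plus two aroylcarbene equivalents (an acyl sulfoxonium ylide).
2. Bis-salicylaldehyde ⇒ an ortho,para'-biphenyldiol by twofold ortho-formylation. The OH ortho to the axis codes for the 8-linked flavone, and the OH para to the axis codes for the 6-linked flavone.
3. Key step: the tetra-ortho-oxygenated axis is made without cross-coupling. Biphenyldiol ⇒ p-quinol ⇒ MOM-directed aryllithium + 2,6-bis(benzyloxy)-1,4-benzoquinone (1,2-addition, then reductive aromatisation).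
4. Ring order: all four benzenoid rings are bought. The axis is made first, then both pyranone rings close in one flask. One BCl3 step frees five OH groups and leaves the 7-OMe.

Assumption: the SMILES has no stereodescriptor and the molecule has no stereocentre; its only stereogenic element, the hindered biaryl axis, is left open in the SMILES, so the compound is made as drawn, racemic about that axis.

Ring 1 is the quinone-derived ring, which becomes the 6-linked unit. Ring 2 is the ring from 3,5-dimethoxyphenol, which becomes the 8-linked unit.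

**Step 1**
Reactants: 1 3,5-dimethoxyphenol
Product: 2 1,3-dimethoxy-5-(methoxymethoxy)benzene
Conditions: NaH, MOMCl, DMF, 0 °C to rt
Reagents that add atoms: chloromethyl methyl ether, COCCl
Why: Williamson-type O-alkylation of the sodium phenoxide installs the MOM group, which protects the phenol and is the strongest ortho-director on the ring for step 3; no stereocentre is formed.

**Step 2**
Reactants: 3 3,5-bis(benzyloxy)phenol
Product: 4 2,6-bis(benzyloxy)-1,4-benzoquinone
Conditions: (KSO3)2NO (2.5 equiv), KH2PO4, acetone–H2O, rt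
Reagents that add atoms: potassium nitrosodisulfonate, [K+].[K+].[O]N(S(=O)(=O)[O-])S(=O)(=O)[O-]
Why: Teuber oxidation, in which one nitroxyl radical removes the phenolic hydrogen and a second delivers oxygen to the free para carbon, gives the p-quinone and leaves the benzyl ethers untouched; no stereocentre is formed.

**Step 3**
Reactants: 2 1,3-dimethoxy-5-(methoxymethoxy)benzene; 4 2,6-bis(benzyloxy)-1,4-benzoquinone
Product: 6 3,5-bis(benzyloxy)-4-[2,4-dimethoxy-6-(methoxymethoxy)phenyl]-4-hydroxycyclohexa-2,5-dien-1-one, via aryllithium 5 (not isolated)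
Conditions: n-BuLi, THF, 0 °C to rt; then cannulate into 4, THF, −78 °C; AcOH quench at −78 °C
Reagents that add atoms: none
Why: Directed ortho-metalation occurs between OMOM and OMe, and the aryllithium then adds 1,2 to the quinone carbonyl flanked by the two OBn groups, because the other carbonyl is a doubly vinylogous ester and the flanking ether oxygens chelate lithium; forming the congested bond at an sp3 carbon avoids the steric penalty of a tetra-ortho cross-coupling, and the new quaternary carbon lies on a mirror plane and is not a stereocentre.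

**Step 4**
Reactants: 6 3,5-bis(benzyloxy)-4-[2,4-dimethoxy-6-(methoxymethoxy)phenyl]-4-hydroxycyclohexa-2,5-dien-1-one
Product: 8 2,6-bis(benzyloxy)-4',6'-dimethoxybiphenyl-2',4-diol, via MOM-protected biphenylol 7 (not isolated)
Conditions: Zn dust, AcOH–THF, rt; filter; then 3 M aq. HCl added to the filtrate, 45 °C
Reagents that add atoms: none
Why: Dissolving-metal reductive aromatisation of a p-quinol (two-electron reduction of the dienone with loss of the para OH as water, the competing dienone–phenol aryl shift being blocked because both neighbouring carbons carry OBn) gives the 4-arylphenol, and acetal hydrolysis then frees the second phenol; 8 is achiral because ring 1 is still symmetric.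

**Step 5**
Reactants: 8 2,6-bis(benzyloxy)-4',6'-dimethoxybiphenyl-2',4-diol
Product: 9 2,6-bis(benzyloxy)-2',4-dihydroxy-4',6'-dimethoxybiphenyl-3,3'-dicarbaldehyde
Conditions: MgCl2 (6 equiv), Et3N (10 equiv), (CH2O)n (15 equiv), MeCN, reflux; 1 M HCl work-up
Reagents that add atoms: formaldehyde (as paraformaldehyde), C=O
Why: Casnati–Skattebøl ortho-formylation runs through a magnesium phenoxide–formaldehyde chelate and is strictly ortho-selective, so ring 2 can react only at C3' and ring 1 only at one of its two enantiotopic positions C3/C5, after which the chelated aldehyde deactivates that ring; the axis becomes stereogenic here and forms as the racemate.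

**Step 6**
Reactants: 10 4-(benzyloxy)benzoyl chloride
Product: 11 1-[4-(benzyloxy)phenyl]-2-[dimethyl(oxo)-λ6-sulfanylidene]ethan-1-one
Conditions: Me3S(O)I (3 equiv), KOt-Bu (3 equiv), THF, reflux; then 10, 0 °C to rt
Reagents that add atoms: trimethylsulfoxonium iodide, C[S+](C)(C)=O.[I-]
Why: C-acylation of the Corey–Chaykovsky methylide by the acid chloride, with a second equivalent of methylide acting as base, gives the stabilised crystalline acyl sulfoxonium ylide; no stereocentre is formed.

**Step 7**
Reactants: 9 2,6-bis(benzyloxy)-2',4-dihydroxy-4',6'-dimethoxybiphenyl-3,3'-dicarbaldehyde; 11 1-[4-(benzyloxy)phenyl]-2-[dimethyl(oxo)-λ6-sulfanylidene]ethan-1-one (3 equiv)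
Product: 13 5,7-bis(benzyloxy)-2-[4-(benzyloxy)phenyl]-6-{2-[4-(benzyloxy)phenyl]-5,7-dimethoxy-4-oxo-4H-chromen-8-yl}-4H-chromen-4-one, via bis(1,3-diketone) 12 (not isolated)
Conditions: [Cp*RhCl2]2 (5 mol %), AgSbF6 (20 mol %), PivOH (2 equiv), DCE, 100 °C
Reagents that add atoms: none
Why: Phenoxide-directed aldehydic C–H activation by trivalent rhodium, aroylcarbene transfer from the sulfoxonium ylide with loss of DMSO, migratory insertion and protodemetalation give an o-hydroxyaryl 1,3-diketone that cyclodehydrates under the acidic conditions (the known salicylaldehyde-to-chromone annulation, run here on both aldehydes in one flask); since the only free OH next to each acyl group is O-4 in ring 1 and O-2' in ring 2, ring 1 must close to the 6-linked flavone and ring 2 to the 8-linked flavone, and the axis is not affected.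

**Step 8**
Reactants: 13 5,7-bis(benzyloxy)-2-[4-(benzyloxy)phenyl]-6-{2-[4-(benzyloxy)phenyl]-5,7-dimethoxy-4-oxo-4H-chromen-8-yl}-4H-chromen-4-one
Product: 14 7'-O-methylagathisflavone
Conditions: BCl3 (12 equiv), C6HMe5 (12 equiv), CH2Cl2, −78 to 0 °C; then H2O
Reagents that add atoms: none
Why: Lewis-acid dealkylation with a cation scavenger removes all four benzyl groups as benzyl cations trapped by pentamethylbenzene, and chelation-controlled demethylation removes only the 5-OMe that can bind boron together with the C4 carbonyl, so the non-chelating 7-OMe of the 8-linked unit survives; no stereochemical element is touched.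

**Compound list**
1 | 3,5-dimethoxyphenol | COc1cc(O)cc(OC)c1 | starting material
2 | 1,3-dimethoxy-5-(methoxymethoxy)benzene | COCOc1cc(OC)cc(OC)c1 | intermediate
3 | 3,5-bis(benzyloxy)phenol | Oc1cc(OCc2ccccc2)cc(OCc2ccccc2)c1 | starting material
4 | 2,6-bis(benzyloxy)-1,4-benzoquinone | O=C1C=C(OCc2ccccc2)C(=O)C(OCc2ccccc2)=C1 | intermediate
5 | [2,4-dimethoxy-6-(methoxymethoxy)phenyl]lithium | [Li]c1c(OC)cc(OC)cc1OCOC | intermediate
6 | 3,5-bis(benzyloxy)-4-[2,4-dimethoxy-6-(methoxymethoxy)phenyl]-4-hydroxycyclohexa-2,5-dien-1-one | O=C1C=C(OCc2ccccc2)C(O)(c2c(OC)cc(OC)cc2OCOC)C(OCc2ccccc2)=C1 | intermediate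
7 | 2,6-bis(benzyloxy)-4',6'-dimethoxy-2'-(methoxymethoxy)biphenyl-4-ol | COCOc1cc(OC)cc(OC)c1-c1c(OCc2ccccc2)cc(O)cc1OCc1ccccc1 | intermediate
8 | 2,6-bis(benzyloxy)-4',6'-dimethoxybiphenyl-2',4-diol | COc1cc(O)c(-c2c(OCc3ccccc3)cc(O)cc2OCc2ccccc2)c(OC)c1 | intermediate
9 | 2,6-bis(benzyloxy)-2',4-dihydroxy-4',6'-dimethoxybiphenyl-3,3'-dicarbaldehyde (racemic axis) | O=Cc1c(O)cc(OCc2ccccc2)c(-c2c(O)c(C=O)c(OC)cc2OC)c1OCc1ccccc1 | intermediate
10 | 4-(benzyloxy)benzoyl chloride | O=C(Cl)c1ccc(OCc2ccccc2)cc1 | starting material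
11 | 1-[4-(benzyloxy)phenyl]-2-[dimethyl(oxo)-λ6-sulfanylidene]ethan-1-one | CS(C)(=O)=CC(=O)c1ccc(OCc2ccccc2)cc1 | intermediate
12 | 1,1'-[2,6-bis(benzyloxy)-2',4-dihydroxy-4',6'-dimethoxybiphenyl-3,3'-diyl]bis{3-[4-(benzyloxy)phenyl]propane-1,3-dione} | O=C(CC(=O)c1ccc(OCc2ccccc2)cc1)c1c(O)cc(OCc2ccccc2)c(-c2c(O)c(C(=O)CC(=O)c3ccc(OCc4ccccc4)cc3)c(OC)cc2OC)c1OCc1ccccc1 | intermediate
13 | 5,7-bis(benzyloxy)-2-[4-(benzyloxy)phenyl]-6-{2-[4-(benzyloxy)phenyl]-5,7-dimethoxy-4-oxo-4H-chromen-8-yl}-4H-chromen-4-one | COc1cc(OC)c2c(=O)cc(-c3ccc(OCc4ccccc4)cc3)oc2c1-c1c(OCc2ccccc2)cc2oc(-c3ccc(OCc4ccccc4)cc3)cc(=O)c2c1OCc1ccccc1 | intermediate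
14 | 7'-O-methylagathisflavone | COc1cc(O)c2c(=O)cc(-c3ccc(O)cc3)oc2c1-c1c(O)cc2oc(-c3ccc(O)cc3)cc(=O)c2c1O | target

**Total step count:** 8. **Longest linear sequence:** 6 (steps 1, 3, 4, 5, 7, 8; the branch through steps 2, 3, 4, 5, 7, 8 is equally long).

**The three steps most likely to fail**

**Quinone addition (step 3).** The hindered aryllithium may attack the unhindered carbonyl instead, or it may simply reduce the quinone by electron transfer. The fallback sets out from 4 and 5 and comes back at 8. It gives up carbonyl addition and makes the axis by Negishi coupling.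
- Compound 4 is reduced with Na2S2O4 to 2,6-bis(benzyloxy)benzene-1,4-diol F1.
- Only the unhindered 4-OH is protected (MOMCl, iPr2NEt) to give 2,6-bis(benzyloxy)-4-(methoxymethoxy)phenol F2.
- The remaining hindered OH is converted with Tf2O and pyridine into 2,6-bis(benzyloxy)-4-(methoxymethoxy)phenyl triflate F3.
- Aryllithium 5 is transmetalated with ZnCl2 to [2,4-dimethoxy-6-(methoxymethoxy)phenyl]zinc chloride F4.
- F3 and F4 are coupled (Pd2(dba)3, RuPhos, THF, 70 °C) to 2,6-bis(benzyloxy)-4',6'-dimethoxy-2',4-bis(methoxymethoxy)biphenyl F5.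
- The aqueous HCl treatment already used in step 4 removes both MOM groups and gives 8.

**Twofold rhodium annulation (step 7).** Both aldehydes are flanked by two ortho substituents, and the directing OH of ring 2 sits next to the axis. Rhodacycle formation may therefore be slow, or decarbonylation may compete. The fallback sets out from 9 and comes back at 13. It builds the three-carbon units by polar chemistry.
- Commercial 1-(benzyloxy)-4-ethynylbenzene is deprotonated with n-BuLi to lithium [4-(benzyloxy)phenyl]acetylide F6.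
- Five equivalents are added to 9 (two are consumed by the phenols; AcOH quench) to give the bis(propargylic alcohol) F7. It forms as a diastereomer mixture, which is of no consequence.
- MnO2 in CH2Cl2 oxidises F7 to the bis(ynone) F8.
- Catalytic DMAP in DMF closes both rings by 6-endo-dig oxa-Michael cyclisation onto the same two free phenols, giving 13.

**Global deprotection (step 8).** Benzyl cations may C-benzylate the very electron-rich phloroglucinol rings despite the scavenger, or the five cleavages may not all finish before the 7-OMe begins to suffer. The fallback sets out from 13 and comes back at 14. It separates the two kinds of cleavage.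
- Hydrogenolysis (H2, Pd/C, THF–MeOH, rt) removes the four benzyl groups without any cationic species. This gives 5,7-dihydroxy-2-(4-hydroxyphenyl)-6-[2-(4-hydroxyphenyl)-5,7-dimethoxy-4-oxo-4H-chromen-8-yl]-4H-chromen-4-one F9.
- AlCl3 in MeCN at reflux then removes only the carbonyl-chelated 5-OMe and gives 14.

**Further compounds**
F1 | step 3 | 2,6-bis(benzyloxy)benzene-1,4-diol | Oc1cc(OCc2ccccc2)c(O)c(OCc2ccccc2)c1
F2 | step 3 | 2,6-bis(benzyloxy)-4-(methoxymethoxy)phenol | COCOc1cc(OCc2ccccc2)c(O)c(OCc2ccccc2)c1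
F3 | step 3 | 2,6-bis(benzyloxy)-4-(methoxymethoxy)phenyl triflate | COCOc1cc(OCc2ccccc2)c(OS(=O)(=O)C(F)(F)F)c(OCc2ccccc2)c1
F4 | step 3 | [2,4-dimethoxy-6-(methoxymethoxy)phenyl]zinc chloride | Cl[Zn]c1c(OC)cc(OC)cc1OCOC
F5 | step 3 | 2,6-bis(benzyloxy)-4',6'-dimethoxy-2',4-bis(methoxymethoxy)biphenyl | COCOc1cc(OC)cc(OC)c1-c1c(OCc2ccccc2)cc(OCOC)cc1OCc1ccccc1
F6 | step 7 | lithium [4-(benzyloxy)phenyl]acetylide | [Li]C#Cc1ccc(OCc2ccccc2)cc1
F7 | step 7 | bis(propargylic alcohol) from 9 (diastereomer mixture) | OC(C#Cc1ccc(OCc2ccccc2)cc1)c1c(O)cc(OCc2ccccc2)c(-c2c(O)c(C(O)C#Cc3ccc(OCc4ccccc4)cc3)c(OC)cc2OC)c1OCc1ccccc1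
F8 | step 7 | bis(ynone) from F7 | O=C(C#Cc1ccc(OCc2ccccc2)cc1)c1c(O)cc(OCc2ccccc2)c(-c2c(O)c(C(=O)C#Cc3ccc(OCc4ccccc4)cc3)c(OC)cc2OC)c1OCc1ccccc1
F9 | step 8 | 5,7-dihydroxy-2-(4-hydroxyphenyl)-6-[2-(4-hydroxyphenyl)-5,7-dimethoxy-4-oxo-4H-chromen-8-yl]-4H-chromen-4-one | COc1cc(OC)c2c(=O)cc(-c3ccc(O)cc3)oc2c1-c1c(O)cc2oc(-c3ccc(O)cc3)cc(=O)c2c1O
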